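## Analysis of the target

1. The target is a cis-fused decahydroquinoline. Quinoline numbering is used: ring A is the piperidine (N1, C2, C3, C4, C4a, C8a), ring B is the carbocycle (C4a, C5–C8, C8a), and the chain on C5 is C1'–C8'.
2. It carries a methyl group on C2, an (E)-oct-2-enoyloxy group on C3 and a 5-hydroxyoctyl chain on C5. The SMILES reads as 2R,3R,4aS,5S,8aR,5'R.
3. H-4a, H-5 and H-8a lie on one face, so N1, C4 and C1' form an all-cis triad on ring B. The C2 methyl group and O3 lie on the face of these hydrogens, so H-2 and H-3 are trans to H-8a and ring A is a 2,6-trans-piperidine.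
4. N1 and C1' are 1,3-related and cis on ring B, which locks the bicycle in the chair–chair form with both equatorial and C4 axial. In this form C8 is axial on ring A, the C2 methyl group is equatorial and O3 is axial.
5. C2 is therefore the thermodynamic epimer as soon as C3 is a ketone, and O3 corresponds to equatorial hydride attack. The hard part is the kinetic all-cis triad, its absolute sense, and the 2,6-trans relation, which imine reduction and enolate or enamine equilibration both deliver the wrong way round.
6. C5' is separated from the ring by four methylene groups and cannot be relayed from it.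
7. The sensitive groups are the enoate (labile to hydrogenation and to conjugate addition), the free secondary amine next to the ester (O-to-N acyl shift), and two secondary alcohols that must be told apart.
8. The plan exploits this feature: ring A (N1–C2(CH3)–C3(O)–C4–C4a–C8a) is the perhydro form of a 2-methylpyridin-3-ol. N1, C2, C3 and the methyl group are the skeleton of alanine, C8a is an acyl carbon, and the all-cis triad is what results when hydrogen reaches such a flat ring from the face opposite the C5 chain.

## Retrosynthetic reasoning

**C3–O acyl bond, N1 and O5' protection (25 ⇒ 24 ⇒ 22 + 23).** The enoate tolerates neither hydrogenation nor hydride, so it is attached last. The carbamate on N1 and the silyl ether on O5' leave O3 as the only acylation site in 22. Both groups fall in one acidic operation.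

**C3–H and C2–H (22 ⇒ 21 ⇒ 20 ⇒ 19).** The axial alcohol is traced back to ketone 20, where a bulky hydride has to enter along the equatorial line. The ketone also makes C2 epimerisable. In the locked chair–chair form the wrong epimer 19 has its methyl group syn-diaxial to C8, so equilibration sets the 2,6-trans relation without a reagent.

**The C–H bonds of ring A (19 ⇒ 18 ⇒ 17).** With C2 and C3 under later control, only C4a and C8a are left, and they share a face with H-5. Ring A is therefore flattened to pyridinol 17, whose single ring stereocentre C5 must send the hydrogen to the opposite face. Any scatter at C2 and C3 in 18 converges in 20.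

**C4a–C8a and C3–C4 (17 ⇒ 16 ⇒ 15), the key cut.** Both rings are opened at once. Ring A becomes a 5-ethoxy-4-methyloxazole and ring B becomes its four-carbon tether ending in a vinyl group. The cut is placed here because it turns the bicycle into a chain with one stereocentre. It also leaves every heteroatom of ring A in a unit that comes from an amino acid, and the forward reaction needs no stereocontrol, since aromatisation erases what the cycloaddition creates.

**Oxazole O–C bond and N1–C8a amide bond (15 ⇒ 14 ⇒ 12 + 13).** Cyclodehydration of an N-acyl amino ester gives the oxazole. The amide joins acid 12 to alanine ester 13, whose stereocentre is lost, so the cheapest enantiomer serves.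

**C5–C1' (12 ⇒ 11 ⇒ 9 + 10).** A carbon that bears a vinyl group and two alkyl arms is the typical product of a catalytic enantioselective SN2' alkylation. This one bond joins chain and tether, creates the dienophile and sets C5, the centre from which C4a, C8a, C2 and C3 are later relayed.

**Fragments (10 ⇒ 6 ⇒ 4 ⇒ 3 ⇒ 1 + 2; 9 ⇒ 7 + 8).** C5' is bought with epoxide 1 and extended by three carbons with 2. The terminal alkene is turned into the bromide for 10. Allylic bromide 9 comes from one cross-metathesis.

## Alternatives that were turned down

**Alternative 1:** (the textbook route) Disconnection of N1–C8a. The forward key step is the reduction of the bicyclic imine A1. A1 forms spontaneously once a C2 amine and a C8a ketone are unmasked in a 2,3-disubstituted cyclohexanone.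
- In the half-chair of A1 with the C2 methyl group equatorial, hydride or hydrogen enters C8a along the axial line. This places H-8a cis to H-2 and gives the 2,6-cis-piperidine, while the target is 2,6-trans.
- C4a is α to the C=N bond and equilibrates through the enamine to the isomer with H-4a trans to H-5, so the all-cis triad cannot be held.
- C2, C3 and C5 would each have to be made separately beforehand, for a key step that sets one centre and sets it wrongly.

**Alternative 2:** Disconnection of C4a–C5 and C8–C8a. The forward key step is the endo Diels–Alder reaction of the enantiopure dihydropyridone A2 with the chain diene A3 to give adduct A4. The stereochemistry is attractive: a cis-dienophile and the endo rule give the triad, and approach anti to the pseudoaxial C2 methyl group gives the 2,6-trans relation.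
- The activating carbonyl must sit on C4, both for reactivity and for the "ortho" orientation that puts C5 next to C4a, whereas the target has oxygen on C3 and a methylene at C4.
- Oxygenation of C3, deoxygenation of C4 and saturation of C6=C7 add five or more corrective operations.
- The C4a=C8a bond of A2 is part of a vinylogous imide and is deactivated by the nitrogen lone pair. With an unactivated 1-alkyl diene it would need forcing conditions, under which A3 isomerises or polymerises.
- A2 itself needs an auxiliary-based synthesis.

**Alternative 3:** Disconnection of N1–C2 and C4a–C8a without passing through an aromatic ring. The forward key step is the intramolecular imino Diels–Alder reaction of the iminium ion made from dienal A5 and a primary amine, giving A6. It closes both rings and would keep the sp3 centres.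
- The four-carbon tether favours the chair-like transition state that leads to the trans ring fusion, which cannot be repaired later.
- The only readily made diene geometry (Z-enol silane, methyl group outside) places the C2 methyl group cis to C5.
- C5 is only a weak allylic control element for the face of the diene.
- A5 combines an acid-labile silyl dienol ether with an aldehyde that has to be condensed under protic or Lewis acidic conditions.

Key step: step 9

Assumption 1: (R)-2-propyloxirane (1) is taken as commercial; it is also the epoxide recovered from hydrolytic kinetic resolution of the racemate.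
Assumption 2: the enantiomer of Taniaphos that gives (5S)-11 is used; both antipodes are available, and the sense of induction has to be confirmed by correlation.

## Route

Step 1
Reactants: 1 (R)-2-propyloxirane; 2 allylmagnesium bromide
Product: 3 (R)-oct-7-en-4-ol
Conditions: CuI (10 mol%), THF/Et2O, −30 °C to 0 °C; then H2O
Reagents that add atoms: none
Why: Copper-catalysed SN2 opening of a terminal epoxide by a Grignard reagent at the unsubstituted carbon. The C–O bond at the stereocentre is untouched, so C5' is bought with 1, and the descriptor stays R because the CIP order does not change.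

Step 2
Reactants: 3 (R)-oct-7-en-4-ol
Product: 4 (R)-tert-butyldimethyl(oct-7-en-4-yloxy)silane
Conditions: TBSCl, imidazole, DMF, rt
Reagents that add atoms: tert-butyldimethylsilyl chloride, CC(C)(C)[Si](C)(C)Cl
Why: Standard silylation. The silyl ether distinguishes O5' from the later O3, survives Grignard formation, base, heat and weakly acidic hydrogenation, and falls together with the carbamate in the last step.

Step 3
Reactants: 4 (R)-tert-butyldimethyl(oct-7-en-4-yloxy)silane
Product: 6 (R)-[(8-bromooctan-4-yl)oxy](tert-butyl)dimethylsilane, via trialkylborane 5 (not isolated)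
Conditions: BH3·THF (0.35 equiv), THF, 0 °C to rt; then Br2, NaOMe/MeOH, 0 °C
Reagents that add atoms: bromine, BrBr; borane–tetrahydrofuran, B.C1CCOC1 (boron only in 5)
Why: Hydroboration–bromination, the anti-Markovnikov hydrobromination of a terminal alkene. Boron goes to the terminal carbon, and methoxide-induced bromodeboronation gives the primary bromide; the silyl ether is inert.

Step 4
Reactants: 7 methyl hex-5-enoate; 8 (E)-1,4-dibromobut-2-ene
Product: 9 methyl (E)-7-bromohept-5-enoate
Conditions: second-generation Hoveyda–Grubbs catalyst (2 mol%), 8 (3 equiv), CH2Cl2, 40 °C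
Reagents that add atoms: none
Why: Olefin cross-metathesis of a terminal alkene with an excess of a symmetrical allylic dibromide. The E isomer is favoured under the reversible conditions, and the ester is a spectator.

Step 5
Reactants: 6 (R)-[(8-bromooctan-4-yl)oxy](tert-butyl)dimethylsilane; 9 methyl (E)-7-bromohept-5-enoate
Product: 11 methyl (5S,10R)-10-(tert-butyldimethylsilyloxy)-5-vinyltridecanoate, via Grignard reagent 10 (not isolated)
Conditions: Mg, Et2O, reflux; then slow addition to 9, CuBr·SMe2 (5 mol%), Taniaphos (6 mol%), CH2Cl2, −75 °C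
Reagents that add atoms: magnesium, [Mg] (only in 10)
Why: Copper-catalysed enantioselective allylic alkylation (SN2') of an E-allylic bromide with an alkyl Grignard reagent. The chiral ferrocenyl diphosphine on copper selects the face of C5 and the γ-position, and at −75 °C the methyl ester is not attacked. Because C5' is already fixed, the minor C5 epimer is a diastereomer and can be removed at a later stage.

Step 6
Reactants: 11 methyl (5S,10R)-10-(tert-butyldimethylsilyloxy)-5-vinyltridecanoate
Product: 12 (5S,10R)-10-(tert-butyldimethylsilyloxy)-5-vinyltridecanoic acid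
Conditions: LiOH, THF/MeOH/H2O, rt; then 1 M HCl to pH 4
Reagents that add atoms: lithium hydroxide, [Li+].[OH-]
Why: Saponification. No stereocentre is α to the carboxyl group, and the brief mild acidification leaves the secondary silyl ether intact.

Step 7
Reactants: 12 (5S,10R)-10-(tert-butyldimethylsilyloxy)-5-vinyltridecanoic acid; 13 L-alanine ethyl ester hydrochloride
Product: 14 ethyl N-[(5S,10R)-10-(tert-butyldimethylsilyloxy)-5-vinyltridecanoyl]-L-alaninate
Conditions: EDC·HCl, HOBt, Et3N, CH2Cl2, 0 °C to rt
Reagents that add atoms: none
Why: Carbodiimide/HOBt amide coupling. Compound 13 brings N1, C2, C3 and the methyl group of ring A. Its stereocentre is erased in step 8, so its configuration does not matter.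

Step 8
Reactants: 14 ethyl N-[(5S,10R)-10-(tert-butyldimethylsilyloxy)-5-vinyltridecanoyl]-L-alaninate
Product: 15 2-[(4S,9R)-9-(tert-butyldimethylsilyloxy)-4-vinyldodecyl]-5-ethoxy-4-methyl-1,3-oxazole
Conditions: PPh3, I2, Et3N, CH2Cl2, 0 °C to rt (PPh3 and I2 premixed)
Reagents that add atoms: none
Why: Robinson–Gabriel-type cyclodehydration under Appel-type activation. The phosphonium reagent activates the amide oxygen, the ester carbonyl oxygen closes the ring, and Et3N removes the α-hydrogen to give the 5-ethoxyoxazole. The basic medium and the absence of free iodine spare the silyl ether and the vinyl group.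

Step 9
Reactants: 15 2-[(4S,9R)-9-(tert-butyldimethylsilyloxy)-4-vinyldodecyl]-5-ethoxy-4-methyl-1,3-oxazole
Product: 17 (5S)-5-[(5R)-5-(tert-butyldimethylsilyloxy)octyl]-2-methyl-5,6,7,8-tetrahydroquinolin-3-ol, via oxygen-bridged cycloadduct 16 (not isolated)
Conditions: o-dichlorobenzene (0.02 M), DBN (1 equiv), BHT (cat.), 180 °C, sealed tube, argon
Reagents that add atoms: none
Why: The oxazole is a cyclic 2-azadiene (C8a=N1–C2=C3) and adds its termini C8a and C3 across the tethered vinyl group (C4a=C4) in a thermal intramolecular [4+2] cycloaddition to give the oxygen-bridged adduct 16. DBN then removes H-4a with opening of the C8a–O bridge bond, the hemiketal formed at C3 expels its ethoxy group, and the 4H-pyridin-3-one tautomerises to the aromatic pyridinol 17, which makes the sequence irreversible. The closest known reaction type is the Kondrat'eva pyridine synthesis, both in its vitamin B6 form (5-ethoxy-4-methyloxazole with unactivated cis-alkenes) and in its intramolecular oxazole–olefin form. Ring B closes by formation of C4a–C8a (type 1 intramolecular Diels–Alder mode, four-carbon tether C5–C8, six-membered, fused), and ring A closes in the same event by formation of C3–C4, its other atoms N1, C2, C3 and the methyl group being those of 13. The three new stereocentres of 16 (C3, C4a, C8a) are erased on aromatisation, so neither endo/exo nor facial selectivity is needed and no stereocentre of the target is set here; C5, a non-acidic allylic centre, passes unchanged and becomes the only control element of the bicycle. The step needs regioselectivity (C8a to the inner and C3 to the terminal alkene carbon), which the short tether enforces because the reversed orientation would give a strained bridged ring; it also needs loss of the ethoxy group rather than of the bridge oxygen, which the acetal-type C3 of a 5-alkoxyoxazole secures under basic conditions. High dilution suppresses intermolecular cycloaddition, and the base keeps the acid-labile oxazole and the silyl ether intact.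

Step 10
Reactants: 17 (5S)-5-[(5R)-5-(tert-butyldimethylsilyloxy)octyl]-2-methyl-5,6,7,8-tetrahydroquinolin-3-ol
Product: 18 (2S,3S,4aS,5S,8aR)-5-[(5R)-5-(tert-butyldimethylsilyloxy)octyl]-2-methyldecahydroquinolin-3-ol
Conditions: H2 (60 bar), 5% Rh/C, EtOH, AcOH (2 equiv), 50 °C; then aq. K2CO3
Reagents that add atoms: none
Why: Heterogeneous cis-hydrogenation of a pyridinium salt on rhodium. Peri (A(1,3)-type) strain with C4–H holds the C5 chain pseudoaxial, so ring A should adsorb by the opposite face and receive all its hydrogen there, which places H-4a and H-8a cis to each other and to H-5. C2 and C3 are formed all-syn at the same time, and any C2/C3 epimers that arise through enol–ketone leakage converge in step 11.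

Step 11
Reactants: 18 (2S,3S,4aS,5S,8aR)-5-[(5R)-5-(tert-butyldimethylsilyloxy)octyl]-2-methyldecahydroquinolin-3-ol
Product: 20 (2R,4aS,5S,8aR)-5-[(5R)-5-(tert-butyldimethylsilyloxy)octyl]-2-methyloctahydroquinolin-3(2H)-one, via (2S)-ketone 19 (not isolated)
Conditions: 2-azaadamantane N-oxyl (5 mol%), CuCl (5 mol%), 2,2'-bipyridine (5 mol%), DMAP (10 mol%), air, MeCN, rt; then DBU (0.2 equiv), rt
Reagents that add atoms: none
Why: Nitroxyl/copper aerobic alcohol oxidation, a reaction type that tolerates unprotected secondary amines. In the locked chair–chair form the kinetic ketone 19 has its C2 methyl group axial and syn-diaxial to C8, so enolisation by DBU should move it to the equatorial position. This sets C2 (2R, 2,6-trans) under thermodynamic control relayed from C5 and C8a.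

Step 12
Reactants: 20 (2R,4aS,5S,8aR)-5-[(5R)-5-(tert-butyldimethylsilyloxy)octyl]-2-methyloctahydroquinolin-3(2H)-one
Product: 21 (2R,3R,4aS,5S,8aR)-5-[(5R)-5-(tert-butyldimethylsilyloxy)octyl]-2-methyldecahydroquinolin-3-ol
Conditions: Li[HB(s-Bu)3] (1.5 equiv), THF, −78 °C; then H2O, acid–base extraction
Reagents that add atoms: none
Why: Reduction of a conformationally fixed cyclic ketone with a bulky trialkylborohydride, which attacks along the equatorial line as it does with 2-methylcyclohexanone. This should give the axial 3R alcohol cis to the equatorial C2 methyl group.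

Step 13
Reactants: 21 (2R,3R,4aS,5S,8aR)-5-[(5R)-5-(tert-butyldimethylsilyloxy)octyl]-2-methyldecahydroquinolin-3-ol
Product: 22 tert-butyl (2R,3R,4aS,5S,8aR)-5-[(5R)-5-(tert-butyldimethylsilyloxy)octyl]-3-hydroxy-2-methyloctahydroquinoline-1(2H)-carboxylate
Conditions: Boc2O (1.5 equiv), MeOH, 45 °C
Reagents that add atoms: di-tert-butyl dicarbonate, CC(C)(C)OC(=O)OC(=O)OC(C)(C)C
Why: Chemoselective carbamoylation of the amine. Without an acyl-transfer catalyst the axial secondary alcohol does not react, and no stereocentre is labile once C3 is an alcohol.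

Step 14
Reactants: 22 tert-butyl (2R,3R,4aS,5S,8aR)-5-[(5R)-5-(tert-butyldimethylsilyloxy)octyl]-3-hydroxy-2-methyloctahydroquinoline-1(2H)-carboxylate; 23 (E)-oct-2-enoic acid
Product: 24 tert-butyl (2R,3R,4aS,5S,8aR)-5-[(5R)-5-(tert-butyldimethylsilyloxy)octyl]-2-methyl-3-[(E)-oct-2-enoyloxy]octahydroquinoline-1(2H)-carboxylate
Conditions: DCC, DMAP, CH2Cl2, 0 °C to rt
Reagents that add atoms: none
Why: Steglich esterification with retention at C3. O3 is the only free nucleophile, and activation of the acid without an acyl chloride/amine pair avoids deconjugation of the E-enoate.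

Step 15
Reactants: 24 tert-butyl (2R,3R,4aS,5S,8aR)-5-[(5R)-5-(tert-butyldimethylsilyloxy)octyl]-2-methyl-3-[(E)-oct-2-enoyloxy]octahydroquinoline-1(2H)-carboxylate
Product: 25 (2R,3R,4aS,5S,8aR)-5-[(5R)-5-hydroxyoctyl]-2-methyldecahydroquinolin-3-yl (E)-oct-2-enoate
Conditions: TFA/CH2Cl2/H2O (5:5:1), 0 °C to rt; then cold sat. aq. NaHCO3
Reagents that add atoms: none
Why: Acidolysis of the tert-butyl carbamate and protodesilylation of the secondary silyl ether in one operation, with the enoate stable to acid. A short, cold, weakly basic work-up liberates the hindered amine without O-to-N acyl shift.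

## Compound list

1 | (R)-2-propyloxirane | CCC[C@@H]1CO1 | starting material
2 | allylmagnesium bromide | C=CC[Mg]Br | starting material
3 | (R)-oct-7-en-4-ol | C=CCC[C@H](O)CCC | intermediate
4 | (R)-tert-butyldimethyl(oct-7-en-4-yloxy)silane | C=CCC[C@H](O[Si](C)(C)C(C)(C)C)CCC | intermediate
5 | tris[(5R)-5-(tert-butyldimethylsilyloxy)octyl]borane (not isolated) | B(CCCC[C@H](O[Si](C)(C)C(C)(C)C)CCC)(CCCC[C@H](O[Si](C)(C)C(C)(C)C)CCC)CCCC[C@H](O[Si](C)(C)C(C)(C)C)CCC | intermediate
6 | (R)-[(8-bromooctan-4-yl)oxy](tert-butyl)dimethylsilane | BrCCCC[C@H](O[Si](C)(C)C(C)(C)C)CCC | intermediate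
7 | methyl hex-5-enoate | C=CCCCC(=O)OC | starting material
8 | (E)-1,4-dibromobut-2-ene | BrC/C=C/CBr | starting material
9 | methyl (E)-7-bromohept-5-enoate | BrC/C=C/CCCC(=O)OC | intermediate
10 | [(5R)-5-(tert-butyldimethylsilyloxy)octyl]magnesium bromide (not isolated) | Br[Mg]CCCC[C@H](O[Si](C)(C)C(C)(C)C)CCC | intermediate
11 | methyl (5S,10R)-10-(tert-butyldimethylsilyloxy)-5-vinyltridecanoate | C=C[C@@H](CCCC[C@H](O[Si](C)(C)C(C)(C)C)CCC)CCCC(=O)OC | intermediate
12 | (5S,10R)-10-(tert-butyldimethylsilyloxy)-5-vinyltridecanoic acid | C=C[C@@H](CCCC[C@H](O[Si](C)(C)C(C)(C)C)CCC)CCCC(=O)O | intermediate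
13 | L-alanine ethyl ester hydrochloride | CCOC(=O)[C@H](C)N.Cl | starting material
14 | ethyl N-[(5S,10R)-10-(tert-butyldimethylsilyloxy)-5-vinyltridecanoyl]-L-alaninate | C=C[C@@H](CCCC[C@H](O[Si](C)(C)C(C)(C)C)CCC)CCCC(=O)N[C@@H](C)C(=O)OCC | intermediate
15 | 2-[(4S,9R)-9-(tert-butyldimethylsilyloxy)-4-vinyldodecyl]-5-ethoxy-4-methyl-1,3-oxazole | C=C[C@@H](CCCC[C@H](O[Si](C)(C)C(C)(C)C)CCC)CCCc1nc(C)c(OCC)o1 | intermediate
16 | oxygen-bridged cycloadduct: 7-oxa-2-azabicyclo[2.2.1]hept-2-ene fused to ring B, O bridge between C3 (bearing OEt) and C8a; endo/exo mixture, the transient centres C3, C4a, C8a left open (not isolated) | CCOC12CC3[C@@H](CCCC[C@H](O[Si](C)(C)C(C)(C)C)CCC)CCCC3(O1)N=C2C | intermediate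
17 | (5S)-5-[(5R)-5-(tert-butyldimethylsilyloxy)octyl]-2-methyl-5,6,7,8-tetrahydroquinolin-3-ol | Cc1nc2c(cc1O)[C@@H](CCCC[C@H](O[Si](C)(C)C(C)(C)C)CCC)CCC2 | intermediate
18 | (2S,3S,4aS,5S,8aR)-5-[(5R)-5-(tert-butyldimethylsilyloxy)octyl]-2-methyldecahydroquinolin-3-ol | O[C@H]1C[C@H]2[C@@H](CCCC[C@H](O[Si](C)(C)C(C)(C)C)CCC)CCC[C@H]2N[C@H]1C | intermediate
19 | (2S,4aS,5S,8aR)-5-[(5R)-5-(tert-butyldimethylsilyloxy)octyl]-2-methyloctahydroquinolin-3(2H)-one (not isolated) | O=C1C[C@H]2[C@@H](CCCC[C@H](O[Si](C)(C)C(C)(C)C)CCC)CCC[C@H]2N[C@H]1C | intermediate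
20 | (2R,4aS,5S,8aR)-5-[(5R)-5-(tert-butyldimethylsilyloxy)octyl]-2-methyloctahydroquinolin-3(2H)-one | O=C1C[C@H]2[C@@H](CCCC[C@H](O[Si](C)(C)C(C)(C)C)CCC)CCC[C@H]2N[C@@H]1C | intermediate
21 | (2R,3R,4aS,5S,8aR)-5-[(5R)-5-(tert-butyldimethylsilyloxy)octyl]-2-methyldecahydroquinolin-3-ol | O[C@@H]1C[C@H]2[C@@H](CCCC[C@H](O[Si](C)(C)C(C)(C)C)CCC)CCC[C@H]2N[C@@H]1C | intermediate
22 | tert-butyl (2R,3R,4aS,5S,8aR)-5-[(5R)-5-(tert-butyldimethylsilyloxy)octyl]-3-hydroxy-2-methyloctahydroquinoline-1(2H)-carboxylate | O[C@@H]1C[C@H]2[C@@H](CCCC[C@H](O[Si](C)(C)C(C)(C)C)CCC)CCC[C@H]2N(C(=O)OC(C)(C)C)[C@@H]1C | intermediate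
23 | (E)-oct-2-enoic acid | CCCCC/C=C/C(=O)O | starting material
24 | tert-butyl (2R,3R,4aS,5S,8aR)-5-[(5R)-5-(tert-butyldimethylsilyloxy)octyl]-2-methyl-3-[(E)-oct-2-enoyloxy]octahydroquinoline-1(2H)-carboxylate | CCCCC/C=C/C(=O)O[C@@H]1C[C@H]2[C@@H](CCCC[C@H](O[Si](C)(C)C(C)(C)C)CCC)CCC[C@H]2N(C(=O)OC(C)(C)C)[C@@H]1C | intermediate
25 | (2R,3R,4aS,5S,8aR)-5-[(5R)-5-hydroxyoctyl]-2-methyldecahydroquinolin-3-yl (E)-oct-2-enoate | CCCCC/C=C/C(=O)O[C@@H]1C[C@H]2[C@@H](CCCC[C@H](O)CCC)CCC[C@H]2N[C@@H]1C | target

## Step count and least certain steps

Total step count: 15. Longest linear sequence: 14 steps (1, 2, 3, then 5 to 15, starting from 1); step 4 is the only side branch.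

**Step 9 (key step).**
- What may go wrong: the unactivated vinyl group may react too slowly. At the temperature then needed, the 5-ethoxyoxazole may decompose thermally or be hydrolysed by traces of water. The bridge may also open with loss of the bridge oxygen instead of the ethoxy group, which would leave an ether on C3.
- Fallback: activate the dienophile and remove the activating group as a gas. It sets out from 15. Cross-metathesis with acrylic acid (second-generation Hoveyda–Grubbs catalyst) gives the enoic acid F1. Its double bond is electron-poor and polarity-matched, since the nucleophilic oxazole terminus C8a meets the β-carbon C4a. Heating in toluene at about 110 °C should bring about the known decarboxylative variant of the Kondrat'eva reaction. The pyridinol-4-carboxylic acid F2 (written as its aromatic tautomer) loses carbon dioxide through its β-keto acid tautomer, and the route is rejoined at 17.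

**Step 10.**
- What may go wrong: facial selectivity may be incomplete if the chain is not held pseudoaxial. Enamine or iminium intermediates may desorb, with epimerisation at C4a or trans fusion. The C3–O bond may undergo hydrogenolysis, and the tetrasubstituted pyridine may be taken up slowly.
- Fallback: replace surface hydrogenation by a stepwise ionic reduction that stops at the ketone. It sets out from 17. Benzyl bromide in hot MeCN gives the pyridinium bromide F3. Homogeneous hydrogenation with [Ir(cod)Cl]2/PPh3, NaHCO3 and H2, the known reduction of 3-hydroxypyridinium salts to piperidin-3-ones, gives the N-benzyl ketone F4. In this path the ring-fusion enamine should be protonated at C4a anti to the pseudoaxial chain, the iminium ion should take up hydride at C8a from the face opposite the now axial chain, and C2 equilibrates in the flask. Hydrogenolysis over Pd(OH)2/C returns to 20, so steps 10 and 11 are both replaced.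

**Step 11.**
- What may go wrong: the α-amino ketone may be dehydrogenated further at the C2–N bond under copper and air. The amino alcohol may chelate copper and stall the catalysis. Epimerisation may remain incomplete.
- Fallback: mask the nitrogen during the oxidation. It sets out from 18. Boc2O gives the carbamate F5, and Dess–Martin periodinane gives the N-Boc ketone F6. Me3SiOTf/2,6-lutidine followed by MeOH removes the carbamate without touching the silyl ether. DBU then equilibrates C2, and the route is rejoined at 20.

**Step 12.**
- What may go wrong: facial selectivity may be lost. The axial face of C3 carries only H-4a and the nitrogen lone pair, while the equatorial line of approach lies on the side of the axial C8, so axial attack may compete even for a bulky hydride.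
- Fallback: turn the error into the solution by inversion. It sets out from 20. NaBH4 in MeOH at low temperature gives the equatorial alcohol F7 by axial attack, and Boc2O gives the carbamate F8. A Mitsunobu reaction with 23 (PPh3, diisopropyl azodicarboxylate) forms the ester with inversion at C3 and rejoins the route at 24.

**Step 5.**
- What may go wrong: direct SN2 substitution may compete and give the linear isomer. Enantioselectivity may be eroded by the Z content of 9 or by the long functionalised Grignard reagent. The reagent may attack the ester.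
- Fallback: set C5 on a ring and then open the ring. It sets out from 10. Copper-catalysed enantioselective conjugate addition to cyclohex-2-enone (CuBr·SMe2, ferrocenyl diphosphine) with trapping by Me3SiCl gives the silyl enol ether F9, whose double bond lies between the future C8a and C4a. Ozonolysis with Me2S work-up cleaves exactly this bond to the aldehyde acid F10. Wittig methylenation with Ph3P=CH2 (2.2 equiv, low temperature, to limit epimerisation at C5) rejoins the route at 12, so steps 4 to 6 are replaced.

## Further compounds

F1 | step 9 | (2E,4S,9R)-9-(tert-butyldimethylsilyloxy)-4-[3-(5-ethoxy-4-methyl-1,3-oxazol-2-yl)propyl]dodec-2-enoic acid | OC(=O)/C=C/[C@@H](CCCC[C@H](O[Si](C)(C)C(C)(C)C)CCC)CCCc1nc(C)c(OCC)o1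
F2 | step 9 | (5S)-5-[(5R)-5-(tert-butyldimethylsilyloxy)octyl]-3-hydroxy-2-methyl-5,6,7,8-tetrahydroquinoline-4-carboxylic acid | Cc1nc2c(c(C(=O)O)c1O)[C@@H](CCCC[C@H](O[Si](C)(C)C(C)(C)C)CCC)CCC2
F3 | step 10 | (5S)-1-benzyl-5-[(5R)-5-(tert-butyldimethylsilyloxy)octyl]-3-hydroxy-2-methyl-5,6,7,8-tetrahydroquinolin-1-ium bromide | Cc1[n+](Cc3ccccc3)c2c(cc1O)[C@@H](CCCC[C@H](O[Si](C)(C)C(C)(C)C)CCC)CCC2.[Br-]
F4 | step 10 | (2R,4aS,5S,8aR)-1-benzyl-5-[(5R)-5-(tert-butyldimethylsilyloxy)octyl]-2-methyloctahydroquinolin-3(2H)-one | O=C1C[C@H]2[C@@H](CCCC[C@H](O[Si](C)(C)C(C)(C)C)CCC)CCC[C@H]2N(Cc2ccccc2)[C@@H]1C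
F5 | step 11 | tert-butyl (2S,3S,4aS,5S,8aR)-5-[(5R)-5-(tert-butyldimethylsilyloxy)octyl]-3-hydroxy-2-methyloctahydroquinoline-1(2H)-carboxylate | O[C@H]1C[C@H]2[C@@H](CCCC[C@H](O[Si](C)(C)C(C)(C)C)CCC)CCC[C@H]2N(C(=O)OC(C)(C)C)[C@H]1C
F6 | step 11 | tert-butyl (2S,4aS,5S,8aR)-5-[(5R)-5-(tert-butyldimethylsilyloxy)octyl]-2-methyl-3-oxooctahydroquinoline-1(2H)-carboxylate | O=C1C[C@H]2[C@@H](CCCC[C@H](O[Si](C)(C)C(C)(C)C)CCC)CCC[C@H]2N(C(=O)OC(C)(C)C)[C@H]1C
F7 | step 12 | (2R,3S,4aS,5S,8aR)-5-[(5R)-5-(tert-butyldimethylsilyloxy)octyl]-2-methyldecahydroquinolin-3-ol | O[C@H]1C[C@H]2[C@@H](CCCC[C@H](O[Si](C)(C)C(C)(C)C)CCC)CCC[C@H]2N[C@@H]1C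
F8 | step 12 | tert-butyl (2R,3S,4aS,5S,8aR)-5-[(5R)-5-(tert-butyldimethylsilyloxy)octyl]-3-hydroxy-2-methyloctahydroquinoline-1(2H)-carboxylate | O[C@H]1C[C@H]2[C@@H](CCCC[C@H](O[Si](C)(C)C(C)(C)C)CCC)CCC[C@H]2N(C(=O)OC(C)(C)C)[C@@H]1C
F9 | step 5 | ({(3S)-3-[(5R)-5-(tert-butyldimethylsilyloxy)octyl]cyclohex-1-en-1-yl}oxy)trimethylsilane | C[Si](C)(C)OC1=C[C@@H](CCCC[C@H](O[Si](C)(C)C(C)(C)C)CCC)CCC1
F10 | step 5 | (5S,10R)-10-(tert-butyldimethylsilyloxy)-5-formyltridecanoic acid | O=C[C@@H](CCCC[C@H](O[Si](C)(C)C(C)(C)C)CCC)CCCC(=O)O
A1 | alternative 1 | (2R,3R,4aS,5S)-5-[(5R)-5-(tert-butyldimethylsilyloxy)octyl]-2-methyl-2,3,4,4a,5,6,7,8-octahydroquinolin-3-ol | O[C@@H]1C[C@H]2[C@@H](CCCC[C@H](O[Si](C)(C)C(C)(C)C)CCC)CCCC2=N[C@@H]1C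
A2 | alternative 2 | benzyl (R)-2-methyl-4-oxo-3,4-dihydropyridine-1(2H)-carboxylate | C[C@@H]1CC(=O)C=CN1C(=O)OCc1ccccc1
A3 | alternative 2 | (R,E)-tert-butyl(dodeca-9,11-dien-4-yloxy)dimethylsilane | C=C/C=C/CCCC[C@H](O[Si](C)(C)C(C)(C)C)CCC
A4 | alternative 2 | benzyl (2R,4aS,5S,8aR)-5-[(5R)-5-(tert-butyldimethylsilyloxy)octyl]-2-methyl-4-oxo-3,4,4a,5,8,8a-hexahydroquinoline-1(2H)-carboxylate | O=C1[C@H]2[C@@H](CCCC[C@H](O[Si](C)(C)C(C)(C)C)CCC)C=CC[C@H]2N(C(=O)OCc2ccccc2)[C@H](C)C1
A5 | alternative 3 | (5S,6E,8Z)-8-(tert-butyldimethylsilyloxy)-5-[(5R)-5-(tert-butyldimethylsilyloxy)octyl]deca-6,8-dienal | C/C=C(O[Si](C)(C)C(C)(C)C)/C=C/[C@@H](CCCC[C@H](O[Si](C)(C)C(C)(C)C)CCC)CCCC=O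
A6 | alternative 3 | (2R,4aR,5S,8aR)-1-benzyl-3-(tert-butyldimethylsilyloxy)-5-[(5R)-5-(tert-butyldimethylsilyloxy)octyl]-2-methyl-1,2,4a,5,6,7,8,8a-octahydroquinoline | CC(C)(C)[Si](C)(C)OC1=C[C@H]2[C@@H](CCCC[C@H](O[Si](C)(C)C(C)(C)C)CCC)CCC[C@H]2N(Cc2ccccc2)[C@@H]1C
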